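Z, the D built into chains, is the product. E starts the chains, and L is a further species in the flask.

in all of them: E 0.21 mol%
- Friday's: D 5 mM; L 2 mM; run made earlier
- flask: D 10 mM; L 2.00 mM; time 4.0 min

Friday's run (percent of the D charged)

| time / s | Z / % | D / % |
|---|---|---|
| 10.0 | 1 | 98 |
| 12.0 | 1 | 95 |
| 30.0 | 0 | 90 |
| 80.0 | 2 | 79 |

(scatter of a reading: 1.5 percentage points)

- the average divides the monomer in chains by the number of chains begun, living and dead together
- the earlier runs do not show the number of chains; that part of a forecast is a guess
- no earlier run changes the charge of E; that part of a forecast is a guess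

1. average number of monomer units in a chain (chains begun, living or dead) at 4.0 min
2. part of the D that has reacted at 4.0 min

First ask where Friday's D went. By 80.0 s D has lost 21.0% of its charge, but Z reads 2%, with a scatter of 1.5 percentage points. Assume that L takes D one for one. The loss of 1.05 mM stays below Friday's 2 mM of L.

Next ask whether L lasts. Replace each curve by its mean: on Friday, D 4.47 mM and L 1.48 mM. Define τ as mean L divided by its mean rate of loss, which gives 112 s on Friday. With D in excess, L falls pseudo-first-order, so τ scales inversely with mean D. The new flask has mean D 9.00 mM, so its lifetime of L is τ = 55.9 s. The time 4.0 min spans 4.29 lifetimes, which reckons 1.36% of L still there. Check the mean: put in D less the full charge of L, 8.00 mM, and the reckoning gives 2.20%. Either reckoning has nearly all of L reacted.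

So L costs about 20.0% of the D. Commit to c just above that. Leave dp open, since the runs show no number of chains.

The forecast gives c 24% and dp 19, the dp on the guess “If every E starts one chain”.

The flask gives dp 170, 8.95 times the forecast's, and c 25.3%.

D + G → Q + Z (k = 0.690 M⁻¹ s⁻¹); D + Q → Z + Q, rate k2*[Q]*[D] (k = 230 M⁻¹ s⁻¹); L + D → X (k = 2.30 M⁻¹ s⁻¹); 2 D → J (k = 8.90 × 10⁻⁴ M⁻¹ s⁻¹); E → G (k = 0.00160 s⁻¹) At 4.00 min the flask holds the living ends Q at 0.00310 mM, a share 14.8% of the E charged. τ gave 1.36% of L, and the flask holds 1.06% of its charge. A neighbour flask with 0.84 mol% of E has the same charges of D and L, so the reckoning with τ stays as it was, and that flask holds 1.3% of its L.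

The readings stem from a simulated flask from invented constants; the scatter is artificial.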